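## Analysis of the target

The target 36 is a melampolide-type germacranolide. Ring A is a cyclodeca-1(10),4-diene with a Z C1=C10 bond and an E C4=C5 bond, each carrying a methyl group. Ring B is an α-methylene-γ-butyrolactone (O–C6, C7, C11=C13, C12=O) fused to ring A across C6–C7. Four contiguous stereocentres sit on ring A: C6 (S, lactone oxygen), C7 (S, tertiary hydroxyl), C8 (S, secondary hydroxyl) and C9 (R, angelate). H6 and the 7-hydroxyl are cis on ring B, so the ring fusion is cis; O7/O8 are erythro, and O8/O9 are threo with the spatial arrangement of (S,S)-tartaric acid. The sensitive groups are the α-methylene lactone (a Michael acceptor), the angelate (isomerises to the tiglate and does not survive organometallics, hydrides or strong base), the 1,5-diene (transannular cyclisation under acid), the allylic C–O bonds at C6 and C9, and the free 8-hydroxyl next to the lactone (lactone or acyl migration). The synthesis is hard because a ten-membered ring with two trisubstituted alkenes of opposite geometry must be closed, because C7 is a fully substituted, oxygenated carbon between two oxygenated stereocentres, and because only one of three hydroxyls is acylated. The strategy rests on the unit C6(O)–C7–C11(=C13): a homoallylic alcohol whose carbinol carbon C6 is also allylic to C4=C5. This is the retron of a [2,3]-Wittig shift of an ether joining O6 to C13, and that ether lies in a 13-membered ring which contracts to ring A.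

## Retrosynthetic reasoning

**C9–O acyl bond.** Target 36 is cut at the ester into triol lactone 33 and angelic acid (34). The angelate is put on last because it would not survive the organolithium, hydride and fluoride steps. The cut is viable because the 9-hydroxyl is the only unhindered one: the 8-hydroxyl is next to the quaternary C7 and the 7-hydroxyl is tertiary.

**O7, O8, O9 protecting groups.** Triol 33 comes from lactone 32, which carries a methoxymethyl ether on O7 and an acetonide on O8/O9. Both are acid-labile and inert to base, lithium reagents, hydride and fluoride. The acetonide also keeps O8 away from C12 while the lactone is made.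

**Lactone C12–O6 bond.** Lactone 32 is taken back to diol 29 (6-hydroxyl, 12-hydroxyl) and then to its 12-silyl ether 28. C12 is carried at the alcohol level because a C12 carbonyl would make C8–H a vinylogous acidic site and would itself be attacked by the base of the key step. The forward step must oxidise the primary allylic alcohol and lactonise onto O6 only.

**C6–C7 bond (key disconnection).** In 28 the C6–C7 bond is cut while O6 is joined to C13, which gives the 13-membered diallyl ether 25. This one transform removes ring A, both new stereocentres (C6, C7) and the exocyclic methylene, and leaves a strain-free macrocyclic ether. The forward reaction has to lithiate C6 selectively and deliver it to the enol-ether carbon C7 on the correct face.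

**O6–C6 ether bond.** Ether 25 is opened at O6–C6 to chloro alcohol 23, in which C13 bears the hydroxyl and C6 the chloride. The cut is placed at a primary allylic carbon, and the 13-membered ring has little strain.

**C13 and C6 oxidation levels.** In 23 the C13 hydroxymethyl group is the reduced form of an ester, so 23 comes from chloro ester 22, in which the ester carbon is C13 and the C12 silyl ether is already in place. Chloride 22 comes from allylic alcohol 20, and 20 from vinyl iodide 19 by cutting C5–C6. The vinyl iodide masks the C6 alcohol through the earlier base-mediated steps without a protecting group.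

**Enol ether O7–CH2 bond.** Enol ether 19 is the O-alkylation product of β-keto ester 17. The geometry needed is the E one: C8 cis to the ester carbon (later C13) and O7 cis to C12. This is the arrangement a non-chelated enolate prefers.

**C7–C11 bond.** Keto ester 17 is cut between C7 and C11 into Weinreb amide 14 and silyloxy ester 7 (from ethyl 3-hydroxypropanoate, 6). The ester brings C11, C12 with its final silyl ether, and C13.

**C1=C10 alkene.** Amide 14 is cut at the Z alkene into methyl ketone 12 and phosphonium salt 5. An α-alkoxy methyl ketone is the substrate class for which an unstabilised ylide gives the Z trisubstituted alkene.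

**Tartrate core.** Ketone 12 comes from the C2-symmetric bis-Weinreb amide 10 by one methyl addition. Amide 10 comes from acetonide diester 9 and that from diethyl D-tartrate (8), which supplies C8 and C9 with the correct absolute configuration.

**C1–C5 fragment.** Salt 5 comes from diiodide 4, and 4 from iodo alcohol 3. Alcohol 3 is the methylalumination–iodination product of 4-pentyn-1-ol (1), which fixes the E C4=C5 bond.

## Alternatives that were turned down

**Alternative 1:** The disconnection is at C7–C11, with ring B unravelled to an ester on O6. The substrate is A2, the ten-membered C7 ketone carrying a propiolate on O6, a triethylsilyl ether on O8 and the angelate on O9. In the forward step [(Ph3P)CuH]6 (monovalent copper hydride) puts hydride on the alkyne terminus C13, and the copper allenolate attacks the C7 carbonyl through C11 (5-exo aldol). Lactone, tertiary carbinol and exocyclic methylene of A1 then appear together.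
- For it: the tether forces C11 onto the face of C7 where O6 sits, which is the cis fusion of the target. The angelate is already present, so no late choice among three hydroxyls is needed, and a single desilylation finishes the synthesis.
- Against it: it makes only ring B. Ring A must already exist as a 6,8,9-trioxygenated cyclodecadienone, which is the real difficulty. A2 is an α,α'-dioxygenated ketone open to epimerisation at C6 and C8 and to β-elimination. The hydride can also reduce the angelate and, by 1,4-addition, the α-methylene lactone it has just made.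
- Comparison: it is stronger on end-game brevity and on avoiding a selective acylation. The chosen strategy instead builds ring A, C6 and C7 in one event from an acyclic chiral-pool chain.

**Alternative 2:** The disconnection is at C7–C8 with ring B kept as a tetronate. The substrate is A4, a 3-(bromomethyl)-4-(triethylsilyloxy)butenolide whose C6 side chain ends in the C8 aldehyde, with O9 as a PMB ether. In the forward step CrCl2 (divalent chromium) turns the C13 bromide into an allylchromium that adds through C7 to the aldehyde. This forms C7–C8, closes ring A and moves the alkene to C11=C13, giving A3.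
- For it: lactone and methylene are in place before the ring closes, so no redox adjustment follows. Ring A and two stereocentres are made at once under mild, chemoselective conditions.
- Against it: C8 is created in the cyclisation under the influence of C9 and C6 through a medium-ring transition state and cannot be taken from the chiral pool. The α-alkoxy aldehyde can epimerise at C9. The allylmetal must bond through a fully substituted, oxygenated C7. The closure is a direct ten-membered cyclisation.
- Comparison: it is at least equal in end-game economy and mildness. The chosen strategy offers C8 and C9 fixed from tartrate, and ring formation by contraction of a 13-membered ether with stereochemistry relayed through a five-membered transition state.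

Key step: step 15

Assumption: the target SMILES is read as the absolute configuration (6S,7S,8S,9R) with a 1(10)Z,4E diene and a (Z)-2-methylbut-2-enoate; the C8/C9 diol then corresponds to (S,S)-tartaric acid (D-series).

## Route

Step 1
Reactants: 1 4-pentyn-1-ol
Product: 3 (4E)-5-iodo-4-methylpent-4-en-1-ol, via alkenylalane 2 (not isolated)
Conditions: AlMe3 (3 equiv), (C5H5)2ZrCl2 (0.25 equiv), CH2Cl2, 0 °C → rt; then I2, THF, −30 °C → 0 °C
Reagents that add atoms: trimethylaluminium, C[Al](C)C; iodine, II
Why: Negishi zirconium-catalysed carboalumination adds methyl and aluminium syn across the alkyne with the metal on the terminal carbon; iodinolysis with retention should give the E vinyl iodide, which fixes the C4=C5 geometry.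

Step 2
Reactants: 3 (4E)-5-iodo-4-methylpent-4-en-1-ol
Product: 4 (1E)-1,5-diiodo-2-methylpent-1-ene
Conditions: I2, PPh3, imidazole, CH2Cl2, 0 °C → rt
Reagents that add atoms: iodine, II
Why: Appel iodination of the primary alcohol; the vinyl iodide is inert.

Step 3
Reactants: 4 (1E)-1,5-diiodo-2-methylpent-1-ene
Product: 5 [(4E)-5-iodo-4-methylpent-4-en-1-yl]triphenylphosphonium iodide
Conditions: PPh3, MeCN, reflux
Reagents that add atoms: triphenylphosphine, c1ccc(cc1)P(c1ccccc1)c1ccccc1
Why: SN2 quaternisation occurs only at the primary alkyl iodide; an sp2 C–I bond does not react with a phosphine without a metal catalyst.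

Step 4
Reactants: 6 ethyl 3-hydroxypropanoate
Product: 7 ethyl 3-[(tert-butyldimethylsilyl)oxy]propanoate
Conditions: TBSCl, imidazole, CH2Cl2, 0 °C → rt
Reagents that add atoms: tert-butyldimethylsilyl chloride, CC(C)(C)[Si](C)(C)Cl
Why: Standard silylation; this silyl ether becomes the C12 protecting group and stays until after the key step.

Step 5
Reactants: 8 diethyl D-tartrate
Product: 9 diethyl (4S,5S)-2,2-dimethyl-1,3-dioxolane-4,5-dicarboxylate
Conditions: 2,2-dimethoxypropane, p-TsOH·H2O (cat.), cyclohexane, reflux with removal of MeOH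
Reagents that add atoms: 2,2-dimethoxypropane, COC(C)(C)OC
Why: Acid-catalysed transacetalisation of the threo diol to the trans dioxolane; the stereocentres are not touched.

Step 6
Reactants: 9 diethyl (4S,5S)-2,2-dimethyl-1,3-dioxolane-4,5-dicarboxylate
Product: 10 (4S,5S)-N4,N5-dimethoxy-N4,N5,2,2-tetramethyl-1,3-dioxolane-4,5-dicarboxamide
Conditions: MeNH(OMe)·HCl, i-PrMgCl, THF, −20 °C → 0 °C
Reagents that add atoms: N,O-dimethylhydroxylamine hydrochloride, CNOC.Cl
Why: Aminolysis of both esters by the magnesium amide made in the flask; the low temperature and the thermodynamic preference for the trans dioxolane guard the α-stereocentres.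

Step 7
Reactants: 10 (4S,5S)-N4,N5-dimethoxy-N4,N5,2,2-tetramethyl-1,3-dioxolane-4,5-dicarboxamide
Product: 12 (4S,5S)-5-acetyl-N-methoxy-N,2,2-trimethyl-1,3-dioxolane-4-carboxamide, via magnesium hemiaminal chelate 11 (not isolated)
Conditions: MeMgBr (1.3 equiv), THF, −15 °C; aq. NH4Cl
Reagents that add atoms: methylmagnesium bromide, C[Mg]Br
Why: Weinreb ketone synthesis; the first adduct is a stable chelate that does not collapse before the quench and retards attack on the neighbouring amide, so the C2-symmetric diamide should be desymmetrised to the mono-ketone, as is known for tartaric bis-Weinreb amides.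

Step 8
Reactants: 5 [(4E)-5-iodo-4-methylpent-4-en-1-yl]triphenylphosphonium iodide; 12 (4S,5S)-5-acetyl-N-methoxy-N,2,2-trimethyl-1,3-dioxolane-4-carboxamide
Product: 14 (4S,5R)-5-[(2Z,6E)-7-iodo-6-methylhepta-2,6-dien-2-yl]-N-methoxy-N,2,2-trimethyl-1,3-dioxolane-4-carboxamide, via phosphorus ylide 13 (not isolated)
Conditions: KN(SiMe3)2, THF, −78 °C → 0 °C; then 12, −78 °C → rt
Reagents that add atoms: none
Why: Wittig olefination of an unstabilised ylide with an α-alkoxy methyl ketone, the case that places the ylide carbon cis to the oxygenated carbon; this should set C1=C10 as Z (C2 cis to C9). The ketone reacts far faster than the Weinreb amide, and epimerisation at C9 would lead to the less stable cis dioxolane.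

Step 9
Reactants: 7 ethyl 3-[(tert-butyldimethylsilyl)oxy]propanoate; 14 (4S,5R)-5-[(2Z,6E)-7-iodo-6-methylhepta-2,6-dien-2-yl]-N-methoxy-N,2,2-trimethyl-1,3-dioxolane-4-carboxamide
Product: 17 ethyl 2-{[(tert-butyldimethylsilyl)oxy]methyl}-3-{(4S,5R)-5-[(2Z,6E)-7-iodo-6-methylhepta-2,6-dien-2-yl]-2,2-dimethyl-1,3-dioxolan-4-yl}-3-oxopropanoate (both C2 epimers), via lithium ester enolate 15 (not isolated), via lithium hemiaminal adduct 16 (not isolated)
Conditions: LiN(i-Pr)2, 7 (2.5 equiv), THF, −78 °C; then 14, −78 °C → −45 °C; AcOH, −78 °C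
Reagents that add atoms: none
Why: Crossed Claisen acylation of an ester enolate by a Weinreb amide; the tetrahedral adduct persists until the acidic quench, so there is no over-addition, and keeping the enolate cold limits β-elimination of silanolate. The new C11 centre is removed in the next step.

Step 10
Reactants: 17 ethyl 2-{[(tert-butyldimethylsilyl)oxy]methyl}-3-{(4S,5R)-5-[(2Z,6E)-7-iodo-6-methylhepta-2,6-dien-2-yl]-2,2-dimethyl-1,3-dioxolan-4-yl}-3-oxopropanoate
Product: 19 ethyl (2E)-2-{[(tert-butyldimethylsilyl)oxy]methyl}-3-{(4S,5R)-5-[(2Z,6E)-7-iodo-6-methylhepta-2,6-dien-2-yl]-2,2-dimethyl-1,3-dioxolan-4-yl}-3-(methoxymethoxy)prop-2-enoate, via sodium enolate 18 (not isolated)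
Conditions: NaH, THF–DMPU (3:1), 0 °C; then MOMCl, 0 °C
Reagents that add atoms: chloromethyl methyl ether, COCCl
Why: O-alkylation of a β-keto ester enolate by a hard α-chloro ether; C-alkylation would create a quaternary centre and is disfavoured. In the solvent-separated enolate the two oxygens lie apart and the bulky dioxolanyl group sits next to the ester, which can twist, so the ether should form trans to the ester: C8 cis to the future C13, O7 cis to C12.

Step 11
Reactants: 19 ethyl (2E)-2-{[(tert-butyldimethylsilyl)oxy]methyl}-3-{(4S,5R)-5-[(2Z,6E)-7-iodo-6-methylhepta-2,6-dien-2-yl]-2,2-dimethyl-1,3-dioxolan-4-yl}-3-(methoxymethoxy)prop-2-enoate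
Product: 20 ethyl (2E)-2-{[(tert-butyldimethylsilyl)oxy]methyl}-3-{(4S,5R)-5-[(2Z,6E)-8-hydroxy-6-methylocta-2,6-dien-2-yl]-2,2-dimethyl-1,3-dioxolan-4-yl}-3-(methoxymethoxy)prop-2-enoate
Conditions: n-Bu3SnCH2OH, Pd(PPh3)4 (5 mol %), 1,4-dioxane, 85 °C
Reagents that add atoms: (tributylstannyl)methanol, CCCC[Sn](CCCC)(CCCC)CO
Why: Stille coupling (hydroxymethylation) of the vinyl iodide at zerovalent palladium with retention of the E geometry; it reveals C6 as the only free hydroxyl of the molecule.

Step 12
Reactants: 20 ethyl (2E)-2-{[(tert-butyldimethylsilyl)oxy]methyl}-3-{(4S,5R)-5-[(2Z,6E)-8-hydroxy-6-methylocta-2,6-dien-2-yl]-2,2-dimethyl-1,3-dioxolan-4-yl}-3-(methoxymethoxy)prop-2-enoate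
Product: 22 ethyl (2E)-2-{[(tert-butyldimethylsilyl)oxy]methyl}-3-{(4S,5R)-5-[(2Z,6E)-8-chloro-6-methylocta-2,6-dien-2-yl]-2,2-dimethyl-1,3-dioxolan-4-yl}-3-(methoxymethoxy)prop-2-enoate, via allylic mesylate 21 (not isolated)
Conditions: MsCl, 2,4,6-collidine, LiCl, DMF, 0 °C
Reagents that add atoms: lithium chloride, [Li+].[Cl-]
Why: Collington–Meyers chlorination: mesylation followed by SN2 displacement at the primary allylic carbon, without allylic transposition and under non-acidic conditions.

Step 13
Reactants: 22 ethyl (2E)-2-{[(tert-butyldimethylsilyl)oxy]methyl}-3-{(4S,5R)-5-[(2Z,6E)-8-chloro-6-methylocta-2,6-dien-2-yl]-2,2-dimethyl-1,3-dioxolan-4-yl}-3-(methoxymethoxy)prop-2-enoate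
Product: 23 (2Z)-2-{[(tert-butyldimethylsilyl)oxy]methyl}-3-{(4S,5R)-5-[(2Z,6E)-8-chloro-6-methylocta-2,6-dien-2-yl]-2,2-dimethyl-1,3-dioxolan-4-yl}-3-(methoxymethoxy)prop-2-en-1-ol
Conditions: i-Bu2AlH (2.5 equiv), CH2Cl2, −78 °C; aq. potassium sodium tartrate
Reagents that add atoms: none
Why: 1,2-Reduction of the vinylogous carbonate ester to the C13 alcohol; allylic chloride, silyl ether and acetals are inert at −78 °C. The γ-alkoxy allylic alcohol is kept away from acid.

Step 14
Reactants: 23 (2Z)-2-{[(tert-butyldimethylsilyl)oxy]methyl}-3-{(4S,5R)-5-[(2Z,6E)-8-chloro-6-methylocta-2,6-dien-2-yl]-2,2-dimethyl-1,3-dioxolan-4-yl}-3-(methoxymethoxy)prop-2-en-1-ol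
Product: 25 13-membered diallyl ether (O6–C13 ether; 4E; 1(10)Z; C7=C11 enol ether with C8 cis to C13; 7-OMOM; 12-OTBS; (8S,9R) acetonide), via sodium alkoxide 24 (not isolated)
Conditions: NaH, 15-crown-5 (cat.), THF, 45 °C, slow addition to 0.002 M
Reagents that add atoms: none
Why: Intramolecular Williamson ether synthesis (13-exo-tet) of a primary alkoxide on a primary allylic chloride under high dilution; large diallylic ether rings of this kind close without appreciable strain.

Step 15
Reactants: 25 13-membered diallyl ether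
Product: 28 (1(10)Z,4E,6S,7R,8S,9R)-12-[(tert-butyldimethylsilyl)oxy]-8,9-(isopropylidenedioxy)-7-(methoxymethoxy)germacra-1(10),4,11(13)-trien-6-ol, via C6-lithiated ether 26 (not isolated), via lithium alkoxide 27 (not isolated)
Conditions: n-BuLi (2 equiv), THF, −78 °C → −25 °C; aq. NH4Cl
Reagents that add atoms: none
Why: n-BuLi removes a proton from C6, the ether α-carbon that is allylic to the alkyl-substituted C4=C5 bond, and the α-oxyallyl lithium 26 undergoes a concerted suprafacial [2,3]-Wittig shift through a five-membered envelope in which C6 bonds to C7, O6–C13 breaks and the alkene moves to C11=C13, giving alkoxide 27. The closest known reaction type is the [2,3]-Wittig ring contraction of 13-membered diallylic ethers to germacrane carbocycles; what is new here is a fully substituted enol-ether carbon as the accepting terminus. Ring A is closed by contraction of the existing 13-membered ring (formally 10-exo-trig at C7, with C7=C11 exocyclic to the new ring), so no separate medium-ring cyclisation is needed. The C6/C7 relationship follows from the alkene geometry: with C8 cis to C13 and the C5 substituent of the carbanion exo on the envelope (the usual preference, and the arrangement the short C5–C8 tether favours as a cis-fused bicyclic transition state), H6 ends cis to O7 and C5 cis to C8, as the cis-fused lactone requires. The absolute sense at C7 is set by C8: 1,3-allylic strain with C13 holds H8 in the alkene plane, so C9 with the tether lies on one face and the dioxolane C8–O bond on the other, and C6 should be delivered on the C9 face, anti to that C–O bond. The step needs lithiation at C6 and not at C13 or C12; C6 is the least substituted and least electron-rich allylic site, whereas C13 and C12 flank a tetrasubstituted, donor-substituted alkene. It also needs the [2,3] shift to outrun the [1,2] shift, which the low temperature favours. C7, as the oxygen-bearing carbon of the enol ether, is the positively polarised end of the C7=C11 bond and so matches the nucleophilic C6.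

Step 16
Reactants: 28 (1(10)Z,4E,6S,7R,8S,9R)-12-[(tert-butyldimethylsilyl)oxy]-8,9-(isopropylidenedioxy)-7-(methoxymethoxy)germacra-1(10),4,11(13)-trien-6-ol
Product: 29 (1(10)Z,4E,6S,7R,8S,9R)-8,9-(isopropylidenedioxy)-7-(methoxymethoxy)germacra-1(10),4,11(13)-triene-6,12-diol
Conditions: n-Bu4NF, THF, 0 °C → rt
Reagents that add atoms: none
Why: Fluoride cleavage of the primary allylic silyl ether; acetonide and methoxymethyl ether are untouched.

Step 17
Reactants: 29 (1(10)Z,4E,6S,7R,8S,9R)-8,9-(isopropylidenedioxy)-7-(methoxymethoxy)germacra-1(10),4,11(13)-triene-6,12-diol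
Product: 32 (1(10)Z,4E,6S,7R,8S,9R)-8,9-(isopropylidenedioxy)-7-(methoxymethoxy)germacra-1(10),4,11(13)-trien-12,6-olide, via enal 30 (not isolated), via lactol 31 (not isolated)
Conditions: TEMPO (0.2 equiv), PhI(OAc)2 (3 equiv), CH2Cl2, rt
Reagents that add atoms: none
Why: Oxoammonium (TEMPO) oxidation is selective for the primary allylic alcohol; the enal is trapped by the C6 hydroxyl as the five-membered lactol, which is oxidised on to the lactone. O8 is locked in the acetonide, so only the 12,6-olide can form.

Step 18
Reactants: 32 (1(10)Z,4E,6S,7R,8S,9R)-8,9-(isopropylidenedioxy)-7-(methoxymethoxy)germacra-1(10),4,11(13)-trien-12,6-olide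
Product: 33 (1(10)Z,4E,6S,7S,8S,9R)-7,8,9-trihydroxygermacra-1(10),4,11(13)-trien-12,6-olide
Conditions: CF3CO2H–H2O–THF (3:1:1), 0 °C → rt
Reagents that add atoms: none
Why: Acid hydrolysis of the ketal and of the tertiary formal in a water-rich medium; both alkenes carry an allylic oxygen and the lactone deactivates C6–O, which should slow cationic side reactions.

Step 19
Reactants: 33 (1(10)Z,4E,6S,7S,8S,9R)-7,8,9-trihydroxygermacra-1(10),4,11(13)-trien-12,6-olide; 34 angelic acid [(2Z)-2-methylbut-2-enoic acid]
Product: 36 (1(10)Z,4E,6S,7S,8S,9R)-9-angeloyloxy-7,8-dihydroxygermacra-1(10),4,11(13)-trien-12,6-olide (target), via mixed anhydride 35 (not isolated)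
Conditions: 34, 2,4,6-trichlorobenzoyl chloride, Et3N, toluene, rt; then 33, 70 °C (no DMAP)
Reagents that add atoms: none
Why: Yamaguchi-type mixed-anhydride esterification without a nucleophilic catalyst, the protocol that keeps the Z geometry of angelates. The secondary allylic 9-hydroxyl should react alone, because the 8-hydroxyl is flanked by the quaternary C7 and the 7-hydroxyl is tertiary.

## Compound list

1 | 4-pentyn-1-ol | C#CCCCO | starting material
2 | dimethyl[(1E)-5-(dimethylalumanyloxy)-2-methylpent-1-en-1-yl]alumane | C[Al](C)/C=C(\C)CCCO[Al](C)C | intermediate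
3 | (4E)-5-iodo-4-methylpent-4-en-1-ol | OCCC/C(C)=C/I | intermediate
4 | (1E)-1,5-diiodo-2-methylpent-1-ene | ICCC/C(C)=C/I | intermediate
5 | [(4E)-5-iodo-4-methylpent-4-en-1-yl]triphenylphosphonium iodide | C/C(CCC[P+](c1ccccc1)(c1ccccc1)c1ccccc1)=C\I.[I-] | intermediate
6 | ethyl 3-hydroxypropanoate | CCOC(=O)CCO | starting material
7 | ethyl 3-[(tert-butyldimethylsilyl)oxy]propanoate | CCOC(=O)CCO[Si](C)(C)C(C)(C)C | intermediate
8 | diethyl D-tartrate [diethyl (2S,3S)-2,3-dihydroxybutanedioate] | CCOC(=O)[C@@H](O)[C@H](O)C(=O)OCC | starting material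
9 | diethyl (4S,5S)-2,2-dimethyl-1,3-dioxolane-4,5-dicarboxylate | CCOC(=O)[C@H]1OC(C)(C)O[C@@H]1C(=O)OCC | intermediate
10 | (4S,5S)-N4,N5-dimethoxy-N4,N5,2,2-tetramethyl-1,3-dioxolane-4,5-dicarboxamide | CON(C)C(=O)[C@H]1OC(C)(C)O[C@@H]1C(=O)N(C)OC | intermediate
11 | bromomagnesium alkoxide of the mono-methyl hemiaminal adduct of 10 | CON(C)C(C)(O[Mg]Br)[C@H]1OC(C)(C)O[C@@H]1C(=O)N(C)OC | intermediate
12 | (4S,5S)-5-acetyl-N-methoxy-N,2,2-trimethyl-1,3-dioxolane-4-carboxamide | CC(=O)[C@H]1OC(C)(C)O[C@@H]1C(=O)N(C)OC | intermediate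
13 | [(4E)-5-iodo-4-methylpent-4-en-1-ylidene]triphenyl-λ5-phosphane | C/C(CCC=P(c1ccccc1)(c1ccccc1)c1ccccc1)=C\I | intermediate
14 | (4S,5R)-5-[(2Z,6E)-7-iodo-6-methylhepta-2,6-dien-2-yl]-N-methoxy-N,2,2-trimethyl-1,3-dioxolane-4-carboxamide | I/C=C(\C)CC/C=C(/C)[C@H]1OC(C)(C)O[C@@H]1C(=O)N(C)OC | intermediate
15 | lithium enolate of 7 | CCOC(O[Li])=CCO[Si](C)(C)C(C)(C)C | intermediate
16 | lithium alkoxide of the tetrahedral adduct of 15 with 14 | I/C=C(\C)CC/C=C(/C)[C@H]1OC(C)(C)O[C@@H]1C(O[Li])(N(C)OC)C(CO[Si](C)(C)C(C)(C)C)C(=O)OCC | intermediate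
17 | ethyl 2-{[(tert-butyldimethylsilyl)oxy]methyl}-3-{(4S,5R)-5-[(2Z,6E)-7-iodo-6-methylhepta-2,6-dien-2-yl]-2,2-dimethyl-1,3-dioxolan-4-yl}-3-oxopropanoate (C2 epimers) | I/C=C(\C)CC/C=C(/C)[C@H]1OC(C)(C)O[C@@H]1C(=O)C(CO[Si](C)(C)C(C)(C)C)C(=O)OCC | intermediate
18 | sodium enolate of 17 (enolate oxygen trans to the ester) | I/C=C(\C)CC/C=C(/C)[C@H]1OC(C)(C)O[C@@H]1/C([O-])=C(/CO[Si](C)(C)C(C)(C)C)C(=O)OCC.[Na+] | intermediate
19 | ethyl (2E)-2-{[(tert-butyldimethylsilyl)oxy]methyl}-3-{(4S,5R)-5-[(2Z,6E)-7-iodo-6-methylhepta-2,6-dien-2-yl]-2,2-dimethyl-1,3-dioxolan-4-yl}-3-(methoxymethoxy)prop-2-enoate | I/C=C(\C)CC/C=C(/C)[C@H]1OC(C)(C)O[C@@H]1/C(OCOC)=C(/CO[Si](C)(C)C(C)(C)C)C(=O)OCC | intermediate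
20 | ethyl (2E)-2-{[(tert-butyldimethylsilyl)oxy]methyl}-3-{(4S,5R)-5-[(2Z,6E)-8-hydroxy-6-methylocta-2,6-dien-2-yl]-2,2-dimethyl-1,3-dioxolan-4-yl}-3-(methoxymethoxy)prop-2-enoate | OC/C=C(\C)CC/C=C(/C)[C@H]1OC(C)(C)O[C@@H]1/C(OCOC)=C(/CO[Si](C)(C)C(C)(C)C)C(=O)OCC | intermediate
21 | methanesulfonate of 20 | CS(=O)(=O)OC/C=C(\C)CC/C=C(/C)[C@H]1OC(C)(C)O[C@@H]1/C(OCOC)=C(/CO[Si](C)(C)C(C)(C)C)C(=O)OCC | intermediate
22 | ethyl (2E)-2-{[(tert-butyldimethylsilyl)oxy]methyl}-3-{(4S,5R)-5-[(2Z,6E)-8-chloro-6-methylocta-2,6-dien-2-yl]-2,2-dimethyl-1,3-dioxolan-4-yl}-3-(methoxymethoxy)prop-2-enoate | ClC/C=C(\C)CC/C=C(/C)[C@H]1OC(C)(C)O[C@@H]1/C(OCOC)=C(/CO[Si](C)(C)C(C)(C)C)C(=O)OCC | intermediate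
23 | (2Z)-2-{[(tert-butyldimethylsilyl)oxy]methyl}-3-{(4S,5R)-5-[(2Z,6E)-8-chloro-6-methylocta-2,6-dien-2-yl]-2,2-dimethyl-1,3-dioxolan-4-yl}-3-(methoxymethoxy)prop-2-en-1-ol | ClC/C=C(\C)CC/C=C(/C)[C@H]1OC(C)(C)O[C@@H]1/C(OCOC)=C(/CO[Si](C)(C)C(C)(C)C)CO | intermediate
24 | sodium alkoxide of 23 | ClC/C=C(\C)CC/C=C(/C)[C@H]1OC(C)(C)O[C@@H]1/C(OCOC)=C(/CO[Si](C)(C)C(C)(C)C)C[O-].[Na+] | intermediate
25 | 13-membered diallyl ether: O6–C13 ether, 4E, 1(10)Z, C7=C11 enol ether with C8 cis to C13, 7-OMOM, 12-OTBS, (8S,9R)-acetonide | O1C/C=C(\C)CC/C=C(/C)[C@H]2OC(C)(C)O[C@@H]2/C(OCOC)=C(/CO[Si](C)(C)C(C)(C)C)C1 | intermediate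
26 | C6-lithio derivative of 25 | [Li]C1/C=C(\C)CC/C=C(/C)[C@H]2OC(C)(C)O[C@@H]2/C(OCOC)=C(/CO[Si](C)(C)C(C)(C)C)CO1 | intermediate
27 | lithium 6-alkoxide of 28 | C=C(CO[Si](C)(C)C(C)(C)C)[C@@]1(OCOC)[C@@H](O[Li])/C=C(\C)CC/C=C(/C)[C@H]2OC(C)(C)O[C@H]12 | intermediate
28 | (1(10)Z,4E,6S,7R,8S,9R)-12-[(tert-butyldimethylsilyl)oxy]-8,9-(isopropylidenedioxy)-7-(methoxymethoxy)germacra-1(10),4,11(13)-trien-6-ol | C=C(CO[Si](C)(C)C(C)(C)C)[C@@]1(OCOC)[C@@H](O)/C=C(\C)CC/C=C(/C)[C@H]2OC(C)(C)O[C@H]12 | intermediate
29 | (1(10)Z,4E,6S,7R,8S,9R)-8,9-(isopropylidenedioxy)-7-(methoxymethoxy)germacra-1(10),4,11(13)-triene-6,12-diol | C=C(CO)[C@@]1(OCOC)[C@@H](O)/C=C(\C)CC/C=C(/C)[C@H]2OC(C)(C)O[C@H]12 | intermediate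
30 | (1(10)Z,4E,6S,7R,8S,9R)-6-hydroxy-8,9-(isopropylidenedioxy)-7-(methoxymethoxy)germacra-1(10),4,11(13)-trien-12-al | C=C(C=O)[C@@]1(OCOC)[C@@H](O)/C=C(\C)CC/C=C(/C)[C@H]2OC(C)(C)O[C@H]12 | intermediate
31 | 12-hydroxy-6,12-epoxy lactol of 30 (both C12 epimers) | C=C1C(O)O[C@H]2/C=C(\C)CC/C=C(/C)[C@H]3OC(C)(C)O[C@@H]3[C@@]12OCOC | intermediate
32 | (1(10)Z,4E,6S,7R,8S,9R)-8,9-(isopropylidenedioxy)-7-(methoxymethoxy)germacra-1(10),4,11(13)-trien-12,6-olide | C=C1C(=O)O[C@H]2/C=C(\C)CC/C=C(/C)[C@H]3OC(C)(C)O[C@@H]3[C@@]12OCOC | intermediate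
33 | (1(10)Z,4E,6S,7S,8S,9R)-7,8,9-trihydroxygermacra-1(10),4,11(13)-trien-12,6-olide | C=C1C(=O)O[C@H]2/C=C(\C)CC/C=C(/C)[C@@H](O)[C@H](O)[C@@]12O | intermediate
34 | angelic acid [(2Z)-2-methylbut-2-enoic acid] | C/C=C(/C)C(=O)O | starting material
35 | (2Z)-2-methylbut-2-enoic 2,4,6-trichlorobenzoic anhydride | C/C=C(/C)C(=O)OC(=O)c1c(Cl)cc(Cl)cc1Cl | intermediate
36 | (1(10)Z,4E,6S,7S,8S,9R)-9-angeloyloxy-7,8-dihydroxygermacra-1(10),4,11(13)-trien-12,6-olide (CNP0303917.1) | C=C1C(=O)O[C@H]2/C=C(\C)CC/C=C(/C)[C@@H](OC(=O)/C(C)=C\C)[C@H](O)[C@@]12O | target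

## Step count and least certain steps

Total step count: 19. Longest linear sequence: 15 steps (steps 5–19, from diethyl D-tartrate 8). The phosphonium salt (steps 1–3) and the silyloxy ester (step 4) are made separately.

**Step 15 (key step).** Three things can go wrong.
- Lithiation may occur at C13 or C12, helped by coordination of lithium to the methoxymethyl or silyl ether oxygens. This would lead to the regioisomeric shift onto C4 or to silyl migration.
- Bond formation at the fully substituted, electron-rich C7 may be slow enough for the [1,2]-shift or fragmentation of the allyl anion to take over. This acceptor terminus has no precedent in the ring contraction.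
- Delivery to the wrong face of C7 would give the 6,7-diastereomer pair.

**Step 10.** Geometric control in the O-alkylation may be incomplete, and the enolate may lose silanolate by β-elimination before it is trapped. The other geometry is not a loss, because it reaches 25 by a different order of operations; this fallback sets out from 17 and returns at 25. Under chelating conditions (NaH in THF without DMPU, then MOMCl) the Z enol ether F1 is expected. Stille hydroxymethylation as in step 11 would give the Z allylic alcohol F2. Chlorination as in step 12 would proceed through the Z mesylate F3 to the Z chloride F4. In this isomer the silyloxymethyl group is the one cis to C8, so HF·pyridine/pyridine in THF would free it to give the Z hydroxymethyl ester F5. Its sodium alkoxide F6 would close the 13-membered ring to the macrocyclic ester F7. Reduction with i-Bu2AlH would give the macrocyclic allylic alcohol F8, and silylation (TBSCl, imidazole) would give 25.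

**Step 9.** Enolate 15 may eliminate silanolate faster than it acylates the amide, and any excess amide base may attack the N-methoxy group of 14. The fallback replaces the acylation by an aldol reaction followed by oxidation, so that the enolate meets a much faster electrophile at −78 °C. It sets out from 14 and returns at 17. Reduction of 14 with i-Bu2AlH at −78 °C would give the dioxolane carbaldehyde F9. Addition of enolate 15 would give the β-hydroxy ester F10 as a diastereomer mixture. Dess–Martin periodinane would oxidise F10 to 17.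

**Step 18.** During formal cleavage the formaldehyde unit may be transferred to the neighbouring 8-hydroxyl, giving a methylene acetal that cannot be removed. The acid may also trigger transannular cyclisation of the diene or migration of the lactone to O8. The fallback removes the two groups in separate operations of different type; it sets out from 32 and returns at 33. Aqueous acetic acid (AcOH–H2O 4:1, 40 °C) would hydrolyse only the ketal and give the 7-O-methoxymethyl 8,9-diol lactone F11. Me2BBr in CH2Cl2 at −78 °C, followed by aq. NaHCO3, would then cleave the formal to give 33. The hydroxyls are capped as borinates during that cleavage, so they cannot capture the formaldehyde unit.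

**Step 19.** Acylation may reach O8 or both secondary hydroxyls, the angelate may isomerise to the tiglate at 70 °C, and the free 8-hydroxyl may open the lactone under the basic conditions. The fallback acylates before the tertiary position is unmasked; it sets out from 32 and returns at 36. The diol lactone F11 would be made as described for step 18 and esterified with mixed anhydride 35. The methoxymethyl ether on C7 makes the 8-hydroxyl still more hindered and leaves only two hydroxyls to choose from, so the 9-O-angeloyl 7-O-methoxymethyl lactone F12 should result. Me2BBr at −78 °C, then aq. NaHCO3, would remove the formal to give 36.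

## Further compounds

F1 | step 10 | (2Z) isomer of 19 | I/C=C(\C)CC/C=C(/C)[C@H]1OC(C)(C)O[C@@H]1/C(OCOC)=C(\CO[Si](C)(C)C(C)(C)C)C(=O)OCC
F2 | step 10 | (2Z) isomer of 20 | OC/C=C(\C)CC/C=C(/C)[C@H]1OC(C)(C)O[C@@H]1/C(OCOC)=C(\CO[Si](C)(C)C(C)(C)C)C(=O)OCC
F3 | step 10 | (2Z) isomer of 21 | CS(=O)(=O)OC/C=C(\C)CC/C=C(/C)[C@H]1OC(C)(C)O[C@@H]1/C(OCOC)=C(\CO[Si](C)(C)C(C)(C)C)C(=O)OCC
F4 | step 10 | (2Z) isomer of 22 | ClC/C=C(\C)CC/C=C(/C)[C@H]1OC(C)(C)O[C@@H]1/C(OCOC)=C(\CO[Si](C)(C)C(C)(C)C)C(=O)OCC
F5 | step 10 | ethyl 2-(hydroxymethyl) ester with the hydroxymethyl group cis to C8 (desilylated F4) | ClC/C=C(\C)CC/C=C(/C)[C@H]1OC(C)(C)O[C@@H]1/C(OCOC)=C(\CO)C(=O)OCC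
F6 | step 10 | sodium alkoxide of F5 | ClC/C=C(\C)CC/C=C(/C)[C@H]1OC(C)(C)O[C@@H]1/C(OCOC)=C(\C[O-])C(=O)OCC.[Na+]
F7 | step 10 | 13-membered diallyl ether with ethyl ester at C12 | O1C/C=C(\C)CC/C=C(/C)[C@H]2OC(C)(C)O[C@@H]2/C(OCOC)=C(/C(=O)OCC)C1
F8 | step 10 | 13-membered diallyl ether with free 12-hydroxyl | O1C/C=C(\C)CC/C=C(/C)[C@H]2OC(C)(C)O[C@@H]2/C(OCOC)=C(/CO)C1
F9 | step 9 | (4S,5R)-5-[(2Z,6E)-7-iodo-6-methylhepta-2,6-dien-2-yl]-2,2-dimethyl-1,3-dioxolane-4-carbaldehyde | I/C=C(\C)CC/C=C(/C)[C@H]1OC(C)(C)O[C@@H]1C=O
F10 | step 9 | β-hydroxy ester from F9 and 15 (diastereomer mixture at the carbinol and α-carbons; dioxolane as in 14) | I/C=C(\C)CC/C=C(/C)[C@H]1OC(C)(C)O[C@@H]1C(O)C(CO[Si](C)(C)C(C)(C)C)C(=O)OCC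
F11 | step 18 | (1(10)Z,4E,6S,7S,8S,9R)-8,9-dihydroxy-7-(methoxymethoxy)germacra-1(10),4,11(13)-trien-12,6-olide | C=C1C(=O)O[C@H]2/C=C(\C)CC/C=C(/C)[C@@H](O)[C@H](O)[C@@]12OCOC
F12 | step 19 | (1(10)Z,4E,6S,7S,8S,9R)-9-angeloyloxy-8-hydroxy-7-(methoxymethoxy)germacra-1(10),4,11(13)-trien-12,6-olide | C=C1C(=O)O[C@H]2/C=C(\C)CC/C=C(/C)[C@@H](OC(=O)/C(C)=C\C)[C@H](O)[C@@]12OCOC
A1 | alternative 1 | 8-O-triethylsilyl ether of the target | C=C1C(=O)O[C@H]2/C=C(\C)CC/C=C(/C)[C@@H](OC(=O)/C(C)=C\C)[C@H](O[Si](CC)(CC)CC)[C@@]12O
A2 | alternative 1 | ten-membered C7 ketone with 6-O-propiolate, 8-O-triethylsilyl ether and 9-O-angelate | C#CC(=O)O[C@H]1/C=C(\C)CC/C=C(/C)[C@@H](OC(=O)/C(C)=C\C)[C@H](O[Si](CC)(CC)CC)C1=O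
A3 | alternative 2 | 7-O-triethylsilyl 9-O-PMB germacranolide with free 8-hydroxyl | C=C1C(=O)O[C@H]2/C=C(\C)CC/C=C(/C)[C@@H](OCc3ccc(OC)cc3)[C@H](O)[C@@]12O[Si](CC)(CC)CC
A4 | alternative 2 | 3-(bromomethyl)-4-(triethylsilyloxy)butenolide with the C8 aldehyde side chain | BrCC1=C(O[Si](CC)(CC)CC)[C@H](/C=C(\C)CC/C=C(/C)[C@@H](OCc2ccc(OC)cc2)C=O)OC1=O
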